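The route rests on cutting the C2–C1' bond between the pyranone (ring C) and ring B. Ring B has para-related hydroxyls at C2' and C5' and a methoxy at C4', so it is a 5-methoxy-1,4-benzoquinone in its reduced state. The 3-prenylchromone offers one vinylic hydrogen for metalation, at C2 beside O1. A Stille coupling of a chromon-2-ylstannane with 2-bromo-5-methoxy-1,4-benzoquinone, finished by a dithionite work-up in the same flask, attaches ring B with its three oxygens already differentiated and without any B-ring protecting group. The coupling precursor is 5-O-TBS-7-methoxy-3-prenyl-2-(trimethylstannyl)chromone, built from a prenylated acetophenone by enaminone ring closure and C2 lithiation.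

Key step: step 7

Remark: the target has no stereocentre and its only olefin carries two identical methyl groups. It is therefore achiral and no enantiomer has to be selected.

Step 1
Reactants: 1 2',6'-dihydroxy-4'-methoxyacetophenone
Product: 3 1-[4-methoxy-2,6-bis(methoxymethoxy)phenyl]ethan-1-one, via disodium bis-phenoxide 2 (not isolated)
Conditions: NaH (2.2 equiv), THF–DMF, 0 °C; then MOMCl (2.4 equiv), 0 °C → rt
Reagents that add atoms: chloromethyl methyl ether (MOMCl), COCCl
Why: Williamson-type O-alkylation, in which irreversible deprotonation with NaH breaks both OH···O=C hydrogen bonds so that the two equivalent phenoxides are capped by the very reactive chloromethyl ether, leaving the ketone free of acidic protons for the enolate step.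

Step 2
Reactants: 3 1-[4-methoxy-2,6-bis(methoxymethoxy)phenyl]ethan-1-one; 4 prenyl bromide (1-bromo-3-methylbut-2-ene)
Product: 6 1-[4-methoxy-2,6-bis(methoxymethoxy)phenyl]-5-methylhex-4-en-1-one, via lithium enolate 5 (not isolated)
Conditions: LDA (commercial solution, 1.05 equiv), THF, −78 °C; then 4 (0.95 equiv), −78 → −20 °C
Reagents that add atoms: none
Why: Kinetic lithium enolate alkylation, in which the methyl group holds the only enolisable hydrogens, prenyl bromide reacts by direct SN2 at its primary carbon faster than enolates equilibrate in the cold, and the di-ortho-substituted aroyl group together with a slight deficit of bromide disfavours a second alkylation.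

Step 3
Reactants: 6 1-[4-methoxy-2,6-bis(methoxymethoxy)phenyl]-5-methylhex-4-en-1-one
Product: 8 5-hydroxy-7-methoxy-3-(3-methylbut-2-en-1-yl)-4H-chromen-4-one, via E-enaminone 7 (not isolated)
Conditions: t-BuOCH(NMe2)2 (2 equiv), toluene, 100 °C; evaporate; then 2 M HCl, MeOH, 40 °C
Reagents that add atoms: tert-butoxybis(dimethylamino)methane, CC(C)(C)OC(N(C)C)N(C)C
Why: Aminomethylenation followed by acid-induced chromone closure, in which the aminal ester releases tert-butoxide and a formamidinium ion and so condenses with the hindered, weakly acidic α-CH2 more readily than DMF dimethyl acetal would, after which HCl/MeOH removes both MOM acetals and one of the two equivalent phenols adds 6-endo-trig to the enaminone β-carbon with loss of dimethylamine, the prenyl olefin having no neighbouring phenol to trap it.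

Step 4
Reactants: 8 5-hydroxy-7-methoxy-3-(3-methylbut-2-en-1-yl)-4H-chromen-4-one
Product: 9 5-[(tert-butyldimethylsilyl)oxy]-7-methoxy-3-(3-methylbut-2-en-1-yl)-4H-chromen-4-one
Conditions: TBSOTf (1.3 equiv), 2,6-lutidine (2 equiv), CH2Cl2, 0 °C → rt; Et3N-deactivated silica
Reagents that add atoms: tert-butyldimethylsilyl triflate (TBSOTf), CC(C)(C)[Si](C)(C)OS(=O)(=O)C(F)(F)F
Why: Silyl ether formation, in which the hydrogen-bonded 5-OH is too sluggish for TBSCl/imidazole but is silylated by the triflate, removing the acidic proton before metalation, placing a bulky and poorly directing group next to C6–H, and allowing removal at the end with fluoride instead of acid.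

Step 5
Reactants: 9 5-[(tert-butyldimethylsilyl)oxy]-7-methoxy-3-(3-methylbut-2-en-1-yl)-4H-chromen-4-one
Product: 11 5-[(tert-butyldimethylsilyl)oxy]-7-methoxy-3-(3-methylbut-2-en-1-yl)-2-(trimethylstannyl)-4H-chromen-4-one, via 2-lithiochromone 10 (not isolated)
Conditions: TMPH, n-BuLi, THF, 0 °C (LiTMP, 1.2 equiv); 9, −78 °C, 20 min; Me3SnCl (1.4 equiv), −78 → −20 °C; pH 7 buffer; Et3N-deactivated silica
Reagents that add atoms: trimethyltin chloride, C[Sn](C)(C)Cl
Why: Deprotonative lithiation–stannylation, in which C3 is blocked and the sp2 C2–H next to O1 of the electron-poor pyranone is the kinetically most acidic site for the bulky non-nucleophilic amide, so the vinyllithium should form ahead of deprotonation at the allylic CH2 or the aryl C–H and is captured at once by Me3SnCl, a capture that a zinc reagent would undergo only slowly.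

Step 6
Reactants: 12 1-bromo-2,4,5-trimethoxybenzene
Product: 13 2-bromo-5-methoxy-1,4-benzoquinone
Conditions: (NH4)2Ce(NO3)6 (2.5 equiv), MeCN–H2O, 0 °C, 20 min
Reagents that add atoms: water, O
Why: Oxidative demethylation with CAN, in which two one-electron oxidations with ipso attack of water and loss of methanol turn the para-related methoxy carbons C2 and C5 into the quinone carbonyls, the C4 methoxy survives as a vinylogous ester, and the bromine blocks the position where oxidative dimerisation would otherwise start.

Step 7
Reactants: 11 5-[(tert-butyldimethylsilyl)oxy]-7-methoxy-3-(3-methylbut-2-en-1-yl)-2-(trimethylstannyl)-4H-chromen-4-one; 13 2-bromo-5-methoxy-1,4-benzoquinone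
Product: 15 5-[(tert-butyldimethylsilyl)oxy]-2-(2,5-dihydroxy-4-methoxyphenyl)-7-methoxy-3-(3-methylbut-2-en-1-yl)-4H-chromen-4-one, via chromonyl methoxybenzoquinone 14 (not isolated)
Conditions: Pd2(dba)3·CHCl3 (5 mol %), AsPh3 (20 mol %), CuI (20 mol %), degassed DMF, 23 °C, dark, Ar; then EtOAc and sat. aq Na2S2O4 into the same flask, 23 °C, 10 min
Reagents that add atoms: none
Why: Pd(0) inserts into the C–Br bond of 13, which behaves as a vinylogous acyl bromide, CuI speeds the transfer of the crowded chromon-2-yl group from tin to palladium, and reductive elimination forges the C2–C1' bond to give quinone 14. The closest known reaction type is the Pd/Cu-catalysed Stille coupling of alkenyl, α-alkoxyalkenyl and heteroaryl stannanes with bromo-1,4-quinones. No ring is closed and no stereocentre is created, and ring B becomes aromatic only when dithionite delivers two electrons and two protons to 14 during the work-up. Site selectivity on ring B is needed and is secured by the bromine, which sits para to the methoxy-bearing carbon of 13, so the two carbonyl carbons become C2' and C5' and the methoxy carbon becomes C4'. Chemoselectivity comes from the neutral stannane, which unlike a lithium or zinc reagent is not oxidised by the quinone, and from weakly nucleophilic AsPh3, which unlike PPh3 does not add to quinones. Reduction in the same flask removes the electrophilic quinone before the neighbouring prenyl olefin can attack its C–H carbon, the later C6'.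

Step 8
Reactants: 15 5-[(tert-butyldimethylsilyl)oxy]-2-(2,5-dihydroxy-4-methoxyphenyl)-7-methoxy-3-(3-methylbut-2-en-1-yl)-4H-chromen-4-one
Product: 16 artoindonesianin Q, 2-(2,5-dihydroxy-4-methoxyphenyl)-5-hydroxy-7-methoxy-3-(3-methylbut-2-en-1-yl)-4H-chromen-4-one
Conditions: KHF2 (2 equiv), degassed MeOH–THF, 23 °C, Ar
Reagents that add atoms: none
Why: Fluoride-mediated cleavage of an aryl silyl ether, in which the 5-phenoxide is a good leaving group because it is conjugated with C4=O, the hydrogen difluoride keeps the medium slightly acidic so the hydroquinone ring B is not autoxidised, and the prenyl olefin and the methyl ethers are inert.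

Compound list
1 | 2',6'-dihydroxy-4'-methoxyacetophenone | CC(=O)c1c(O)cc(OC)cc1O | starting material
2 | disodium 2-acetyl-5-methoxybenzene-1,3-diolate | CC(=O)c1c([O-])cc(OC)cc1[O-].[Na+].[Na+] | intermediate
3 | 1-[4-methoxy-2,6-bis(methoxymethoxy)phenyl]ethan-1-one | CC(=O)c1c(OCOC)cc(OC)cc1OCOC | intermediate
4 | prenyl bromide (1-bromo-3-methylbut-2-ene) | CC(C)=CCBr | starting material
5 | lithium enolate of 3 (lithium 1-[4-methoxy-2,6-bis(methoxymethoxy)phenyl]ethen-1-olate) | C=C(O[Li])c1c(OCOC)cc(OC)cc1OCOC | intermediate
6 | 1-[4-methoxy-2,6-bis(methoxymethoxy)phenyl]-5-methylhex-4-en-1-one | COCOc1cc(OC)cc(OCOC)c1C(=O)CCC=C(C)C | intermediate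
7 | (E)-2-[(dimethylamino)methylidene]-1-[4-methoxy-2,6-bis(methoxymethoxy)phenyl]-5-methylhex-4-en-1-one (push–pull olefin, geometry labile and of no consequence) | COCOc1cc(OC)cc(OCOC)c1C(=O)/C(CC=C(C)C)=C/N(C)C | intermediate
8 | 5-hydroxy-7-methoxy-3-(3-methylbut-2-en-1-yl)-4H-chromen-4-one | COc1cc(O)c2c(=O)c(CC=C(C)C)coc2c1 | intermediate
9 | 5-[(tert-butyldimethylsilyl)oxy]-7-methoxy-3-(3-methylbut-2-en-1-yl)-4H-chromen-4-one | COc1cc(O[Si](C)(C)C(C)(C)C)c2c(=O)c(CC=C(C)C)coc2c1 | intermediate
10 | 2-lithio derivative of 9 | COc1cc(O[Si](C)(C)C(C)(C)C)c2c(=O)c(CC=C(C)C)c([Li])oc2c1 | intermediate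
11 | 5-[(tert-butyldimethylsilyl)oxy]-7-methoxy-3-(3-methylbut-2-en-1-yl)-2-(trimethylstannyl)-4H-chromen-4-one | COc1cc(O[Si](C)(C)C(C)(C)C)c2c(=O)c(CC=C(C)C)c([Sn](C)(C)C)oc2c1 | intermediate
12 | 1-bromo-2,4,5-trimethoxybenzene | COc1cc(OC)c(OC)cc1Br | starting material
13 | 2-bromo-5-methoxy-1,4-benzoquinone | COC1=CC(=O)C(Br)=CC1=O | intermediate
14 | 2-{5-[(tert-butyldimethylsilyl)oxy]-7-methoxy-3-(3-methylbut-2-en-1-yl)-4-oxo-4H-chromen-2-yl}-5-methoxy-1,4-benzoquinone | COc1cc(O[Si](C)(C)C(C)(C)C)c2c(=O)c(CC=C(C)C)c(C3=CC(=O)C(OC)=CC3=O)oc2c1 | intermediate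
15 | 5-[(tert-butyldimethylsilyl)oxy]-2-(2,5-dihydroxy-4-methoxyphenyl)-7-methoxy-3-(3-methylbut-2-en-1-yl)-4H-chromen-4-one | COc1cc(O[Si](C)(C)C(C)(C)C)c2c(=O)c(CC=C(C)C)c(-c3cc(O)c(OC)cc3O)oc2c1 | intermediate
16 | artoindonesianin Q (achiral) | COc1cc(O)c2c(=O)c(CC=C(C)C)c(-c3cc(O)c(OC)cc3O)oc2c1 | target

Total step count: 8.
Longest linear sequence: 7 steps (steps 1–5, 7 and 8, from 1 to 16). Step 6 is a one-step side branch.

Steps most likely to fail

Step 7. Transfer of the crowded, electron-poor chromon-2-yl group from tin may be slower than several competing processes. These are protodestannylation, methyl transfer, quinone-driven oxidative homocoupling and decay of the bromoquinone. Heating cannot cure this because the quinone does not tolerate it. The fallback brings ring B in as a protected arene and replaces tin by zinc; it sets out from 13 and 9 and rejoins the route at 16. Dithionite reduction of 13 should give 2-bromo-5-methoxybenzene-1,4-diol F1. TBSCl/imidazole in DMF should convert this into 1-bromo-2,5-bis[(tert-butyldimethylsilyl)oxy]-4-methoxybenzene F2. Zincation of 9 with TMPZnCl·LiCl in THF at 25 °C should give the chromon-2-ylzinc chloride F3. This is joined to F2 in a Negishi coupling (Pd(OAc)2, SPhos, THF, 50 °C) to give the tris-silylated flavone F4. KHF2 in MeOH–THF under argon then removes all three aryl silyl ethers and gives 16.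

Step 5. The lithium amide may also deprotonate the doubly allylic CH2 on C3. The 2-lithio species may add to C2 of chromone that is not yet metalated, or decay before it is trapped. The fallback separates metalation from C–Sn bond formation; it sets out from 9 and rejoins the route at 11. The milder zinc amide TMPZnCl·LiCl (THF, 25 °C) should give the non-nucleophilic chromon-2-ylzinc chloride F3. Iodine converts this into 5-[(tert-butyldimethylsilyl)oxy]-2-iodo-7-methoxy-3-prenylchromone F5, which can be purified and stored. Palladium-catalysed stannylation of the C–I bond with hexamethylditin (Pd(PPh3)4, toluene, 90 °C) then delivers 11.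

Step 3. Aminomethylenation of the weakly acidic α-CH2 next to the twisted, di-ortho-substituted aroyl group may stall. Long heating or a long acid treatment would invite decomposition and addition of HCl or methanol across the prenyl olefin. The fallback reverses the order so that a free ortho-phenol assists the one-carbon insertion, the way 3-benzylchromones are commonly made from 2'-hydroxydihydrochalcones. It sets out from 6 and rejoins the route at 8. Brief treatment of 6 with catalytic HCl in MeOH should give 1-(2,6-dihydroxy-4-methoxyphenyl)-5-methylhex-4-en-1-one F6. Heating this with DMF dimethyl acetal in toluene should give the hydrogen-bonded free-phenol enaminone F7, which closes to 8 on stirring with dilute acid.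

Further compounds
F1 | step 7 | 2-bromo-5-methoxybenzene-1,4-diol | COc1cc(O)c(Br)cc1O
F2 | step 7 | 1-bromo-2,5-bis[(tert-butyldimethylsilyl)oxy]-4-methoxybenzene | COc1cc(O[Si](C)(C)C(C)(C)C)c(Br)cc1O[Si](C)(C)C(C)(C)C
F3 | step 7 | {5-[(tert-butyldimethylsilyl)oxy]-7-methoxy-3-(3-methylbut-2-en-1-yl)-4-oxo-4H-chromen-2-yl}zinc chloride | COc1cc(O[Si](C)(C)C(C)(C)C)c2c(=O)c(CC=C(C)C)c([Zn]Cl)oc2c1
F4 | step 7 | 2-{2,5-bis[(tert-butyldimethylsilyl)oxy]-4-methoxyphenyl}-5-[(tert-butyldimethylsilyl)oxy]-7-methoxy-3-(3-methylbut-2-en-1-yl)-4H-chromen-4-one | COc1cc(O[Si](C)(C)C(C)(C)C)c2c(=O)c(CC=C(C)C)c(-c3cc(O[Si](C)(C)C(C)(C)C)c(OC)cc3O[Si](C)(C)C(C)(C)C)oc2c1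
F5 | step 5 | 5-[(tert-butyldimethylsilyl)oxy]-2-iodo-7-methoxy-3-(3-methylbut-2-en-1-yl)-4H-chromen-4-one | COc1cc(O[Si](C)(C)C(C)(C)C)c2c(=O)c(CC=C(C)C)c(I)oc2c1
F6 | step 3 | 1-(2,6-dihydroxy-4-methoxyphenyl)-5-methylhex-4-en-1-one | COc1cc(O)c(C(=O)CCC=C(C)C)c(O)c1
F7 | step 3 | (E)-1-(2,6-dihydroxy-4-methoxyphenyl)-2-[(dimethylamino)methylidene]-5-methylhex-4-en-1-one | COc1cc(O)c(C(=O)/C(CC=C(C)C)=C/N(C)C)c(O)c1
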